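**Retrosynthetic overview**
1. The target is one strain-free, achiral 27-membered ring (C1–C26 plus the ring oxygen) whose only functional group is the lactone C1(=O)–O–C26.
2. Ring-closing disconnection: the C15–C16 bond between two plain methylene carbons, made by one-pot 9-BBN hydroboration and intramolecular palladium-catalysed alkyl–alkyl Suzuki–Miyaura coupling of undec-10-en-1-yl 15-bromopentadecanoate, so the saturated ring forms directly with nothing left to remove.
3. Enabling feature: C15 (14 bonds from the carbonyl carbon C1) and C16 (11 bonds from the ring oxygen) split the ring into C1–C15, which is the carbon chain of the 16-membered lactone 15-pentadecanolide, and C16–C26–O, which is undec-10-en-1-ol with its terminal =CH2 as C16; the remote lactone is inert to 9-BBN and to K3PO4·H2O.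
4. Second disconnection: the ester bond C1–O(C26) to 15-bromopentadecanoic acid and undec-10-en-1-ol; the bromo acid comes from HBr opening of 15-pentadecanolide at its C15–O bond.
5. Ring order: the 16-membered ring of the starting lactone is opened in step 1; the only ring of the target, the 27-membered lactone, is formed last in step 3.

Key step: step 3

Remark: the target has no stereocentre, so no stereocontrol is needed. 15-Pentadecanolide and undec-10-en-1-ol are assumed as the commercial starting materials; 15-bromopentadecanoic acid is also sold and could be entered directly at step 2.

Step 1
Reactants: 1 15-pentadecanolide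
Product: 2 15-bromopentadecanoic acid
Conditions: HBr (33 wt % in AcOH), conc. H2SO4 (cat.), 100 °C, sealed vessel
Reagents that add atoms: hydrogen bromide, Br
Why: Acid-mediated ring opening of a lactone to an ω-bromo acid, in which bromide attacks the primary O-bearing carbon C15 of the protonated lactone in an SN2 alkyl–oxygen cleavage; it is a net addition of HBr, so every atom of both partners should end up in the product.

Step 2
Reactants: 2 15-bromopentadecanoic acid; 3 undec-10-en-1-ol
Product: 4 undec-10-en-1-yl 15-bromopentadecanoate
Conditions: DCC (1.1 equiv), DMAP (0.1 equiv), CH2Cl2, 0 °C to rt
Reagents that add atoms: none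
Why: Steglich esterification of an unhindered acid with a primary alcohol under neutral conditions at room temperature, which should leave the primary bromide and the terminal alkene untouched.

Step 3
Reactants: 4 undec-10-en-1-yl 15-bromopentadecanoate
Product: 6 26-hexacosanolide, via B-alkyl-9-BBN bromo ester 5 (not isolated)
Conditions: 9-BBN dimer (0.53 equiv), THF, 0 °C to rt; then syringe-pump addition (20 h) into Pd(OAc)2 (15 mol %), PCy3 (30 mol %), K3PO4·H2O (3 equiv), THF, rt, final concentration about 2 mM
Reagents that add atoms: none
Why: Proposed new method: anti-Markovnikov hydroboration by 9-BBN puts boron on the terminal =CH2 carbon (C16) and leaves the ester and the primary bromide alone; zerovalent palladium bearing PCy3 then inserts into the primary C15–Br bond by SN2-type oxidative addition, the hydroxide-activated borate passes its primary alkyl group (C16) to divalent palladium within the same molecule, and C(sp3)–C(sp3) reductive elimination from the resulting 28-membered dialkylpalladium species releases the lactone. The closest known reaction type is the intermolecular Suzuki–Miyaura coupling of B-alkyl-9-BBN reagents with unactivated primary alkyl bromides bearing β-hydrogens under Pd(OAc)2/PCy3/K3PO4·H2O at room temperature, which tolerates esters, together with B-alkyl Suzuki macrocyclisations onto alkenyl halides; the extension is an alkyl bromide as the intramolecular partner. The one ring closed, the 27-membered lactone, forms by end-to-end closure in which both reacting sp3 carbons become ring members, and its size is fixed by the terminal regiochemistry of the hydroboration. No stereocentre is created, the target being achiral. The step needs cyclisation to beat oligomerisation and reductive elimination to beat β-hydride elimination: the first should be secured by slow addition of the borane into the catalyst (pseudo-high dilution) and by the strain-free polymethylene tether, the second by the bulky, electron-rich PCy3 ligand at room temperature, while exclusive transfer of the primary alkyl group from boron and the mildness of K3PO4·H2O toward the ester complete the selectivity.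

**Compound list**
1 | 15-pentadecanolide (oxacyclohexadecan-2-one) | O=C1CCCCCCCCCCCCCCO1 | starting material
2 | 15-bromopentadecanoic acid | OC(=O)CCCCCCCCCCCCCCBr | intermediate
3 | undec-10-en-1-ol | OCCCCCCCCCC=C | starting material
4 | undec-10-en-1-yl 15-bromopentadecanoate | C=CCCCCCCCCCOC(=O)CCCCCCCCCCCCCCBr | intermediate
5 | 11-(9-borabicyclo[3.3.1]nonan-9-yl)undecyl 15-bromopentadecanoate | BrCCCCCCCCCCCCCCC(=O)OCCCCCCCCCCCB1C2CCCC1CCC2 | intermediate
6 | 26-hexacosanolide (oxacycloheptacosan-2-one) | O=C1CCCCCCCCCCCCCCCCCCCCCCCCCO1 | target

**Total step count:** 3
**Longest linear sequence:** 3 steps (1 to 2 to 4 to 6)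

**Steps most likely to fail**

Step 3 (Proposed new method). Intermolecular transmetalation may outrun the intramolecular one and give linear and cyclic oligomers. β-Hydride elimination or protodebromination at the alkylpalladium stage may also take over when transmetalation by the tethered borate is slow at high dilution. The fallback makes the same C15–C16 bond intermolecularly at preparative concentration, where the alkyl–alkyl Suzuki coupling is established, and closes the ring at the ester C–O bond instead. It sets out from 2 and 3 and comes back to the route at 6. Compound 2 would be esterified (MeOH, cat. H2SO4, reflux) to methyl 15-bromopentadecanoate F1, and 3 acetylated (Ac2O, pyridine, cat. DMAP) to undec-10-en-1-yl acetate F2. Hydroboration of F2 with 9-BBN in THF would give 11-(9-borabicyclo[3.3.1]nonan-9-yl)undecyl acetate F3, used in solution and coupled with F1 (Pd(OAc)2, PCy3, K3PO4·H2O, THF, rt) to methyl 26-acetoxyhexacosanoate F4. Saponification of both esters (KOH, MeOH/THF/H2O, then HCl) would give 26-hydroxyhexacosanoic acid F5. Yamaguchi macrolactonisation (2,4,6-trichlorobenzoyl chloride, Et3N, THF, then slow addition to DMAP in refluxing toluene) would pass through 26-hydroxyhexacosanoic 2,4,6-trichlorobenzoic anhydride F6 and should close the ring to 6.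

Step 1. Alkyl–oxygen cleavage of the macrolactone may stall, with acetolysis at C15 or acid-catalysed self-esterification to linear oligoesters competing. The fallback separates ring opening from bromination; it sets out from 1 and comes back at 2. Irreversible saponification of 1 (KOH, EtOH/H2O, reflux, then HCl) would give 15-hydroxypentadecanoic acid F7, whose free primary hydroxyl would then be substituted by bromide (48% aq. HBr, conc. H2SO4, reflux) to give 2.

Step 2. The activated acid may rearrange by O-to-N acyl shift to an N-acylurea, or DMAP may be alkylated by the primary bromide, both eroding the esterification. The fallback forms the ester without carboxyl activation and installs bromine afterwards; it sets out from 1 and 3 and comes back at 4. Alkoxide-catalysed ring-opening transesterification of 1 with excess 3 (NaH 0.1 equiv, 3 5 equiv, THF, 60 °C) would give undec-10-en-1-yl 15-hydroxypentadecanoate F8, and Appel bromination (CBr4, PPh3, CH2Cl2, 0 °C) would convert F8 into 4.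

**Further compounds**
F1 | step 3 | methyl 15-bromopentadecanoate | COC(=O)CCCCCCCCCCCCCCBr
F2 | step 3 | undec-10-en-1-yl acetate | CC(=O)OCCCCCCCCCC=C
F3 | step 3 | 11-(9-borabicyclo[3.3.1]nonan-9-yl)undecyl acetate | CC(=O)OCCCCCCCCCCCB1C2CCCC1CCC2
F4 | step 3 | methyl 26-acetoxyhexacosanoate | COC(=O)CCCCCCCCCCCCCCCCCCCCCCCCCOC(C)=O
F5 | step 3 | 26-hydroxyhexacosanoic acid | OC(=O)CCCCCCCCCCCCCCCCCCCCCCCCCO
F6 | step 3 | 26-hydroxyhexacosanoic 2,4,6-trichlorobenzoic anhydride | O=C(CCCCCCCCCCCCCCCCCCCCCCCCCO)OC(=O)c1c(Cl)cc(Cl)cc1Cl
F7 | step 1 | 15-hydroxypentadecanoic acid | OC(=O)CCCCCCCCCCCCCCO
F8 | step 2 | undec-10-en-1-yl 15-hydroxypentadecanoate | C=CCCCCCCCCCOC(=O)CCCCCCCCCCCCCCO
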